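## Retrosynthetic overview

1. Target 12 ⇒ Weinreb amide 10 + 4-MeOC6H4MgBr. The 4-methoxyphenyl ketone is made last, so no aryl-ketone chromophore is present earlier; the labile β-ketoamide carbon C2 is equilibrated at the end under control of C3.
2. 10 ⇒ aryl malonamate 9 by a photo-Fries O→C acyl shift, which forms the (2-hydroxy-4,6-dimethoxyphenyl)–C(=O) bond.
3. 9 ⇒ triflate 8 + malonamate 5 by invertive SN2, which forms C2–C3 and sets C3 (R) from methyl (S)-mandelate 6 via Weinreb amide 7.
4. 5 ⇒ Meldrum's acid 1 + 3,5-dimethoxyphenol 2 + amine 3 (malonate linchpin).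
5. No ring is formed; all four benzene rings are bought.

Assumption: N-(4-aminobutyl)benzamide 3 is bought as a catalogue compound (free base), and the (2R,3R) form of the target is taken to be the more stable, crystallising epimer at the configurationally labile C2.

## Route

Step 1
Reactants: 1 Meldrum's acid (2,2-dimethyl-1,3-dioxane-4,6-dione); 2 3,5-dimethoxyphenol; 3 N-(4-aminobutyl)benzamide
Product: 5 3,5-dimethoxyphenyl 3-{[4-(benzoylamino)butyl]amino}-3-oxopropanoate, via aryl hydrogen malonate 4 (not isolated)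
Conditions: 1 + 2, toluene, 100 °C, 4 h; then DCC, HOBt (cat.), CH2Cl2, 0 °C, slow addition of 3, → 20 °C
Reagents that add atoms: none
Why: Thermal ring opening of Meldrum's acid by the phenol gives the aryl hydrogen malonate, and carbodiimide activation (amide coupling through the aryloxycarbonyl ketene) then acylates the primary amine far faster than the amine can aminolyse the electron-rich aryl ester; no stereocenter is involved.

Step 2
Reactants: 6 methyl (S)-mandelate
Product: 7 (2S)-2-hydroxy-N-methoxy-N-methyl-2-phenylacetamide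
Conditions: MeNHOMe·HCl (1.5 equiv), i-PrMgCl (4.2 equiv), THF, −20 → 0 °C
Reagents that add atoms: N,O-dimethylhydroxylamine hydrochloride, CNOC.Cl
Why: Weinreb amidation of the ester by the magnesium amide of N,O-dimethylhydroxylamine, with the hydroxyl masked in the flask as its magnesium alkoxide, which keeps the adjacent C–H non-acidic so the purchased stereocenter is untouched.

Step 3
Reactants: 7 (2S)-2-hydroxy-N-methoxy-N-methyl-2-phenylacetamide; 5 3,5-dimethoxyphenyl 3-{[4-(benzoylamino)butyl]amino}-3-oxopropanoate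
Product: 9 3,5-dimethoxyphenyl (3R)-2-{[4-(benzoylamino)butyl]carbamoyl}-4-[methoxy(methyl)amino]-4-oxo-3-phenylbutanoate (mixture of C2 epimers), via mandelamide triflate 8 (not isolated)
Conditions: Tf2O (1.05 equiv), 2,6-lutidine, CH2Cl2, −78 °C; cold silica plug (pentane/CH2Cl2); then 5, NaH (1.0 equiv), THF, −40 → 0 °C
Reagents that add atoms: trifluoromethanesulfonic anhydride, O=S(=O)(OS(=O)(=O)C(F)(F)F)C(F)(F)F (its triflyl group is carried only by intermediate 8 and leaves again as triflate)
Why: SN2 alkylation of a soft, weakly basic malonamate enolate by an α-carbonyl benzylic triflate proceeds with clean inversion, so the (S) centre bought in 6 becomes the (R) centre C3, while the amide α-hydrogen is too weakly acidic to be enolised by the nucleophile; C2 forms as an epimer mixture and is fixed in step 5.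

Step 4
Reactants: 9 3,5-dimethoxyphenyl (3R)-2-{[4-(benzoylamino)butyl]carbamoyl}-4-[methoxy(methyl)amino]-4-oxo-3-phenylbutanoate
Product: 10 (3R)-N1-[4-(benzoylamino)butyl]-2-(2-hydroxy-4,6-dimethoxybenzoyl)-N4-methoxy-N4-methyl-3-phenylbutanediamide (mixture of C2 epimers)
Conditions: hν (280 nm LED), degassed MeCN, 5 mM, 20 °C, quartz flow coil
Reagents that add atoms: none
Why: Proposed new method: photo-Fries rearrangement of an α-branched aryl malonamate (an aryl 2-carbamoylalkanoate), a substrate class on which it has not been shown – excitation of the 3,5-dimethoxyphenyl ester (the main absorber at 280 nm, since no aryl ketone is present yet) homolyses the ArO–C(=O) bond to a caged singlet pair of 3,5-dimethoxyphenoxyl and carbamoyl-substituted acyl radicals, which should recombine at one of the two equivalent ortho carbons (the para carbon is flanked by two methoxy groups) faster than the acyl radical loses CO, and tautomerisation gives the hydrogen-bonded 2-hydroxyaryl ketone, which is photostable through excited-state proton transfer; the closest known reaction type is the photo-Fries rearrangement of simple aryl alkanoates and dihydrocinnamates to 2-hydroxyaryl ketones; C3 is not involved and stays R.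

Step 5
Reactants: 10 (3R)-N1-[4-(benzoylamino)butyl]-2-(2-hydroxy-4,6-dimethoxybenzoyl)-N4-methoxy-N4-methyl-3-phenylbutanediamide
Product: 12 (2R,3R)-N-[4-(benzoylamino)butyl]-2-(2-hydroxy-4,6-dimethoxybenzoyl)-4-(4-methoxyphenyl)-4-oxo-3-phenylbutanamide, via C2-epimeric diketone mixture 11 (not isolated)
Conditions: 4-MeOC6H4MgBr (6 equiv), THF, −20 → 20 °C; aq. citric acid, 0 °C; then N-methylmorpholine (10 mol %), i-PrOAc/heptane, 45 → 5 °C, crystallisation
Reagents that add atoms: 4-methoxyphenylmagnesium bromide, COc1ccc([Mg]Br)cc1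
Why: Weinreb ketone synthesis in which the first equivalents of Grignard reagent deprotonate the phenol, the β-ketoamide carbon and the amide N–H groups (protecting the hydroxyaryl ketone as its enolate) and the chelated tetrahedral intermediate prevents over-addition and keeps C3 non-enolisable until the acidic quench; the labile C2 then epimerises through its enol under the weak amine base, which cannot touch C3, and the (2R,3R) epimer is collected by crystallisation-induced diastereomer transformation, so C2 is controlled by C3.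

## Compound list

1 | Meldrum's acid (2,2-dimethyl-1,3-dioxane-4,6-dione) | CC1(C)OC(=O)CC(=O)O1 | starting material
2 | 3,5-dimethoxyphenol | COc1cc(O)cc(OC)c1 | starting material
3 | N-(4-aminobutyl)benzamide | NCCCCNC(=O)c1ccccc1 | starting material
4 | 3-(3,5-dimethoxyphenoxy)-3-oxopropanoic acid (aryl hydrogen malonate, not isolated) | COc1cc(OC(=O)CC(=O)O)cc(OC)c1 | intermediate
5 | 3,5-dimethoxyphenyl 3-{[4-(benzoylamino)butyl]amino}-3-oxopropanoate | COc1cc(OC(=O)CC(=O)NCCCCNC(=O)c2ccccc2)cc(OC)c1 | intermediate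
6 | methyl (S)-mandelate (methyl (2S)-2-hydroxy-2-phenylacetate) | COC(=O)[C@@H](O)c1ccccc1 | starting material
7 | (2S)-2-hydroxy-N-methoxy-N-methyl-2-phenylacetamide | CON(C)C(=O)[C@@H](O)c1ccccc1 | intermediate
8 | (1S)-2-[methoxy(methyl)amino]-2-oxo-1-phenylethyl trifluoromethanesulfonate (not isolated) | CON(C)C(=O)[C@@H](OS(=O)(=O)C(F)(F)F)c1ccccc1 | intermediate
9 | 3,5-dimethoxyphenyl (3R)-2-{[4-(benzoylamino)butyl]carbamoyl}-4-[methoxy(methyl)amino]-4-oxo-3-phenylbutanoate (C2 epimer mixture) | CON(C)C(=O)[C@@H](c1ccccc1)C(C(=O)NCCCCNC(=O)c1ccccc1)C(=O)Oc1cc(OC)cc(OC)c1 | intermediate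
10 | (3R)-N1-[4-(benzoylamino)butyl]-2-(2-hydroxy-4,6-dimethoxybenzoyl)-N4-methoxy-N4-methyl-3-phenylbutanediamide (C2 epimer mixture) | CON(C)C(=O)[C@@H](c1ccccc1)C(C(=O)NCCCCNC(=O)c1ccccc1)C(=O)c1c(O)cc(OC)cc1OC | intermediate
11 | (3R)-N-[4-(benzoylamino)butyl]-2-(2-hydroxy-4,6-dimethoxybenzoyl)-4-(4-methoxyphenyl)-4-oxo-3-phenylbutanamide (C2 epimer mixture, not isolated) | COc1ccc(C(=O)[C@@H](c2ccccc2)C(C(=O)NCCCCNC(=O)c2ccccc2)C(=O)c2c(O)cc(OC)cc2OC)cc1 | intermediate
12 | (2R,3R)-N-[4-(benzoylamino)butyl]-2-(2-hydroxy-4,6-dimethoxybenzoyl)-4-(4-methoxyphenyl)-4-oxo-3-phenylbutanamide | COc1ccc(C(=O)[C@@H](c2ccccc2)[C@@H](C(=O)NCCCCNC(=O)c2ccccc2)C(=O)c2c(O)cc(OC)cc2OC)cc1 | target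

## Step count and risks

Total step count: 5. Longest linear sequence: 4 steps (6 → 7 → 9 → 10 → 12, or 1 → 5 → 9 → 10 → 12).

**Step 3 (triflate SN2).** The benzylic triflate 8 may decompose or partly ionise, and the aryl malonate enolate can O-alkylate or lose aryloxide. Fallback: set out from alcohol 7 and Meldrum's acid 1 and avoid both the sulfonate and any base. A Mitsunobu C-alkylation (PPh3, DIAD, THF, 0 °C; inversion) gives (2R)-2-(2,2-dimethyl-4,6-dioxo-1,3-dioxan-5-yl)-N-methoxy-N-methyl-2-phenylacetamide F1. Heating F1 with phenol 2 (toluene, 90 °C) opens the dioxanedione to (3R)-2-[(3,5-dimethoxyphenoxy)carbonyl]-4-[methoxy(methyl)amino]-4-oxo-3-phenylbutanoic acid F2. DCC coupling of F2 with amine 3 comes back to the route at 9.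

**Step 4 (proposed new photo-Fries).** Possible failures are low conversion (the product acts as an inner filter), para recombination, decarbonylation of the acyl radical, or simple ester photolysis back to phenol 2. Fallback with known chemistry, in which the phenol is unveiled last instead of being made by an acyl shift: set out from amine 3 and triflate 8. Purchased 1-(2,4,6-trimethoxyphenyl)ethanone undergoes Claisen condensation with dimethyl carbonate (NaH, THF, reflux) to methyl 3-oxo-3-(2,4,6-trimethoxyphenyl)propanoate F3. Thermal aminolysis with 3 (toluene, 110 °C) gives N-[4-(benzoylamino)butyl]-3-oxo-3-(2,4,6-trimethoxyphenyl)propanamide F4. Its sodium enolate displaces the triflate of 8 with inversion to give (3R)-N1-[4-(benzoylamino)butyl]-N4-methoxy-N4-methyl-3-phenyl-2-(2,4,6-trimethoxybenzoyl)butanediamide F5. BCl3 (CH2Cl2, −78 → 0 °C) then removes one ortho methyl ether by chelation to the ketone, coming back to the route at 10.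

**Step 5 (Grignard addition and C2 equilibration).** The hindered Weinreb amide inside a magnesium polyanion may add sluggishly or erode C3, and the crystallising epimer may not be (2R); in that case the epimers are separated and the unwanted one re-equilibrated. Fallback, which replaces the organometallic addition by a base-free cross-coupling: set out from ester 6 and malonamate 5. Ester 6 is converted with AlMe3/EtSH (CH2Cl2, 0 °C) into S-ethyl (2S)-2-hydroxy-2-phenylethanethioate F6. Tf2O/2,6-lutidine gives S-ethyl (2S)-2-phenyl-2-[(trifluoromethanesulfonyl)oxy]ethanethioate F7. The sodium enolate of 5 displaces the triflate with inversion to give 3,5-dimethoxyphenyl (3R)-2-{[4-(benzoylamino)butyl]carbamoyl}-4-(ethylsulfanyl)-4-oxo-3-phenylbutanoate F8. Irradiation as in step 4 gives S-ethyl (2R)-3-{[4-(benzoylamino)butyl]carbamoyl}-4-(2-hydroxy-4,6-dimethoxyphenyl)-4-oxo-2-phenylbutanethioate F9. Liebeskind–Srogl coupling with 4-methoxyphenylboronic acid (Pd2(dba)3, tri(2-furyl)phosphine, copper thiophene-2-carboxylate CuO2CC4H3S, THF, 50 °C) comes back to the route at 11, which is equilibrated to 12 as in step 5.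

## Further compounds

F1 | step 3 | (2R)-2-(2,2-dimethyl-4,6-dioxo-1,3-dioxan-5-yl)-N-methoxy-N-methyl-2-phenylacetamide | CON(C)C(=O)[C@@H](c1ccccc1)C1C(=O)OC(C)(C)OC1=O
F2 | step 3 | (3R)-2-[(3,5-dimethoxyphenoxy)carbonyl]-4-[methoxy(methyl)amino]-4-oxo-3-phenylbutanoic acid (C2 epimer mixture) | CON(C)C(=O)[C@@H](c1ccccc1)C(C(=O)O)C(=O)Oc1cc(OC)cc(OC)c1
F3 | step 4 | methyl 3-oxo-3-(2,4,6-trimethoxyphenyl)propanoate | COC(=O)CC(=O)c1c(OC)cc(OC)cc1OC
F4 | step 4 | N-[4-(benzoylamino)butyl]-3-oxo-3-(2,4,6-trimethoxyphenyl)propanamide | COc1cc(OC)c(C(=O)CC(=O)NCCCCNC(=O)c2ccccc2)c(OC)c1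
F5 | step 4 | (3R)-N1-[4-(benzoylamino)butyl]-N4-methoxy-N4-methyl-3-phenyl-2-(2,4,6-trimethoxybenzoyl)butanediamide (C2 epimer mixture) | CON(C)C(=O)[C@@H](c1ccccc1)C(C(=O)NCCCCNC(=O)c1ccccc1)C(=O)c1c(OC)cc(OC)cc1OC
F6 | step 5 | S-ethyl (2S)-2-hydroxy-2-phenylethanethioate | CCSC(=O)[C@@H](O)c1ccccc1
F7 | step 5 | S-ethyl (2S)-2-phenyl-2-[(trifluoromethanesulfonyl)oxy]ethanethioate | CCSC(=O)[C@@H](OS(=O)(=O)C(F)(F)F)c1ccccc1
F8 | step 5 | 3,5-dimethoxyphenyl (3R)-2-{[4-(benzoylamino)butyl]carbamoyl}-4-(ethylsulfanyl)-4-oxo-3-phenylbutanoate (C2 epimer mixture) | CCSC(=O)[C@@H](c1ccccc1)C(C(=O)NCCCCNC(=O)c1ccccc1)C(=O)Oc1cc(OC)cc(OC)c1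
F9 | step 5 | S-ethyl (2R)-3-{[4-(benzoylamino)butyl]carbamoyl}-4-(2-hydroxy-4,6-dimethoxyphenyl)-4-oxo-2-phenylbutanethioate (C3 epimer mixture) | CCSC(=O)[C@@H](c1ccccc1)C(C(=O)NCCCCNC(=O)c1ccccc1)C(=O)c1c(O)cc(OC)cc1OC
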